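## Retrosynthetic overview

1. **Feature the strategy rests on.** Ring A of the target is ring A of (+)-podocarpic acid in the same absolute sense. This covers C4 with its axial oxygenated carbon C19 and methyl C18, C5 (5α-H), and quaternary C10 (β-methyl C20). The aromatic ring C of podocarpic acid can be burnt away so that only its fusion carbons C8 and C9 survive, as two carboxyl groups.
2. **End game, read backwards.** The C15 acid comes from an allyl ester and the C19 angelate from a late acylation. C13–C16 comes from syn methylcupration of a C13≡C14 ynoate, which gives 13Z. C14–C15 and C12–C13 come from acetylide chemistry. C8–C17 comes from methyl coupling of the kinetic C7=C8 enol triflate of a C8 ketone, next to which C9 can be equilibrated.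
3. **Key disconnection C8–C9.** Ring B closes again when C9 of an (E)-C9=C11–C12–SiMe3 allylsilane attacks the C8 aldehyde. The C11=C12 vinyl group left behind is the root of the side chain.
4. **Order of rings.** Ring A is bought. Ring C is removed and ring B opened in step 4. Ring B is rebuilt in step 11, and no other ring is made.
5. **Design points.** C19 is masked as a TIPS ether, because an acyl group could not be removed later beside the C15 ester and would compete in the hydride and organolithium steps. The allylsilane is made E by Takai olefination and Negishi coupling, because a non-stabilised ylide would give mainly the Z olefin.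

Key step: step 11

Remark on the chemistry: labdane numbering (C1–C20) is kept for every compound, including the seco compounds 5–11. α and β refer to the usual drawing with C20 β.

## Route

Step 1
Reactants: 1 (+)-podocarpic acid
Product: 2 methyl 12-methoxypodocarpa-8,11,13-trien-19-oate
Conditions: MeI (3 equiv), K2CO3, DMF, rt
Reagents that add atoms: iodomethane, CI
Why: O-alkylation (SN2 on MeI, Williamson type) is insensitive to the hindrance of the axial C19 carboxylate and caps the phenol in the same operation, which keeps ring C electron-rich for step 4.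

Step 2
Reactants: 2 methyl 12-methoxypodocarpa-8,11,13-trien-19-oate
Product: 3 12-methoxypodocarpa-8,11,13-trien-19-ol
Conditions: LiAlH4, THF, reflux
Reagents that add atoms: none
Why: Ester reduction with LiAlH4; the hindered axial ester needs reflux, nothing else in 2 is reducible, and quaternary C4 cannot epimerise.

Step 3
Reactants: 3 12-methoxypodocarpa-8,11,13-trien-19-ol
Product: 4 12-methoxy-19-(triisopropylsilyloxy)podocarpa-8,11,13-triene
Conditions: TIPSOTf, 2,6-lutidine, CH2Cl2, 0 °C to rt
Reagents that add atoms: triisopropylsilyl triflate, CC(C)[Si](C(C)C)(C(C)C)OS(=O)(=O)C(F)(F)F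
Why: Silylation with a silyl triflate is reactive enough for the neopentyl C19 hydroxyl; the TIPS ether has no arene or carbonyl group, so it should outlast RuO4, hydrides, organometallics and a Lewis acid at −78 °C, and it can be removed by fluoride beside an ester.

Step 4
Reactants: 4 12-methoxy-19-(triisopropylsilyloxy)podocarpa-8,11,13-triene
Product: 5 ring A 8,9-diacid (C19 OTIPS)
Conditions: RuCl3·xH2O (5 mol %), NaIO4 (20 equiv), EtOAc/MeCN/H2O 2:2:3, rt
Reagents that add atoms: sodium periodate, [Na+].[O-]I(=O)(=O)=O; water, O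
Why: Catalytic RuO4 degradation of an arene to carboxylic acids; the electrophilic oxidant attacks the anisole ring far faster than C–H bonds, burns C11–C14 away and leaves the two ring-fusion carbons C8 and C9 as CO2H, as is known for tetralin-type phenols and anisoles, while C4, C5 and C10 are untouched.

Step 5
Reactants: 5 ring A 8,9-diacid (C19 OTIPS)
Product: 6 C8 methyl ester C9 acid
Conditions: EDC·HCl (1.05 equiv), DMAP (0.1 equiv), MeOH (5 equiv), CH2Cl2, 0 °C to rt
Reagents that add atoms: methanol, CO
Why: Steglich esterification under steric control; only the unhindered C8 acid is activated and trapped by MeOH at a useful rate, the C9 acid on quaternary C10 stays free, and any seven-membered anhydride that forms is opened by MeOH at the same C8 carbonyl.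

Step 6
Reactants: 6 C8 methyl ester C9 acid
Product: 7 C9 primary alcohol C8 methyl ester
Conditions: BH3·THF (2 equiv), THF, 0 °C to rt; then H2O
Reagents that add atoms: none
Why: Borane reduction of a carboxylic acid through its acyloxyborane is much faster than ester reduction, also for tertiary-alkyl acids, so only C9 goes to the alcohol.

Step 7
Reactants: 7 C9 primary alcohol C8 methyl ester
Product: 8 C9 aldehyde C8 methyl ester
Conditions: Dess–Martin periodinane, CH2Cl2, rt
Reagents that add atoms: none
Why: Dess–Martin oxidation stops at the aldehyde, which sits on quaternary C10 and therefore can neither enolise nor epimerise.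

Step 8
Reactants: 8 C9 aldehyde C8 methyl ester
Product: 9 (E)-C9=C11 vinyl iodide C8 methyl ester
Conditions: CrCl2 (6 equiv), CHI3 (2 equiv), THF, 0 °C to rt
Reagents that add atoms: iodoform, IC(I)I
Why: Takai olefination; the gem-dichromium species from CHI3 and CrCl2 adds to the aldehyde and eliminates to the E-iodoalkene, the bulk of C10 reinforcing the E preference, whereas a β-silyl non-stabilised ylide would give mainly the Z olefin, whose CH2SiMe3 group would be pressed against C1 and C20 in step 11; ester and silyl ether are inert to divalent chromium.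

Step 9
Reactants: 9 (E)-C9=C11 vinyl iodide C8 methyl ester
Product: 10 (E)-allylsilane C8 methyl ester
Conditions: Me3SiCH2MgCl, ZnCl2, THF, 0 °C; then 9, Pd(PPh3)4 (5 mol %), THF, rt
Reagents that add atoms: (trimethylsilyl)methylmagnesium chloride, C[Si](C)(C)C[Mg]Cl
Why: Negishi coupling of an alkenyl iodide proceeds with retention of olefin geometry at the unhindered C11, and the organozinc reagent leaves the methyl ester alone.

Step 10
Reactants: 10 (E)-allylsilane C8 methyl ester
Product: 11 (E)-allylsilane C8 aldehyde (cyclisation precursor)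
Conditions: i-Bu2AlH (1.1 equiv), CH2Cl2, −78 °C; MeOH, then aq potassium sodium tartrate
Reagents that add atoms: none
Why: Partial ester reduction with i-Bu2AlH; the aluminium hemiacetal is stable at −78 °C and collapses to the aldehyde only on work-up, and the ester is the only reducible group because C19 carries no acyl group.

Step 11
Reactants: 11 (E)-allylsilane C8 aldehyde (cyclisation precursor)
Product: 12 19-(triisopropylsilyloxy)-13,14,15,16,17-pentanorlabd-11-en-8α-ol (8α-hydroxy-9β-vinyl bicycle)
Conditions: BF3·OEt2 (1.2 equiv), 2,6-di-tert-butyl-4-methylpyridine (0.2 equiv), CH2Cl2 (0.005 M), −78 °C; aq NaHCO3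
Reagents that add atoms: none
Why: BF3 binds the C8 aldehyde oxygen, the γ-carbon C9 of the allylsilane attacks C8 anti to the C12–Si bond (SE2′), the charge building at C11 is held by the β-silicon effect, and loss of Me3Si to fluoride leaves the C11=C12 vinyl group, which is an intramolecular Hosomi–Sakurai allylation, an established way to 2-vinylcyclohexanols. Ring B (C5–C6–C7–C8–C9–C10) closes 6-exo-trig at the carbonyl carbon, with the C9=C11 bond exocyclic to the new ring, through a chair whose two anchors, C5–C6 and C10–C9, are already trans-diequatorial on ring A, so only a trans-decalin can result. At C8 the complexed oxygen should take the equatorial α site because the axial β site is syn-axial to the C20 methyl group, and this centre is erased in step 14 anyway. At C9 the C11 arm should sit pseudo-equatorial (β, 9α-H), away from the axial hydrogens on C5 and C7, and a minor 9-epimer is harmless because step 14 equilibrates C9. The step needs γ-regioselectivity, which silicon secures (attack through C11 would give an unstabilised cation and a seven-membered ring), and it needs cyclisation to outrun protodesilylation, which is secured by the E geometry that keeps CH2SiMe3 clear of C1 and C20 so that C–Si can align with the π system, by low temperature and dilution, and by the hindered pyridine as proton trap.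

Step 12
Reactants: 12 8α-hydroxy-9β-vinyl bicycle
Product: 14 19-(triisopropylsilyloxy)-13,14,15,16,17-pentanorlabdane-8α,12-diol, via B-alkyl-9-BBN adduct 13 (not isolated)
Conditions: 9-BBN (2.5 equiv), THF, 0 to 40 °C; then aq NaOH, H2O2, 0 °C to rt
Reagents that add atoms: hydrogen peroxide, OO; 9-BBN, B1C2CCCC1CCC2 (atoms kept only in 13)
Why: Hydroboration–oxidation with 9-BBN places boron on the terminal C12 (anti-Markovnikov), and it is run before C8 is oxidised because an α-vinyl ketone would slip into conjugation as the C9=C11 enone.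

Step 13
Reactants: 14 8α,12-diol
Product: 15 12-TBS ether of the 8α,12-diol
Conditions: TBSCl (1.05 equiv), imidazole, CH2Cl2, 0 °C
Reagents that add atoms: tert-butyldimethylsilyl chloride, CC(C)(C)[Si](C)(C)Cl
Why: Selective silylation; the unhindered primary C12 hydroxyl reacts far faster than the secondary C8 hydroxyl flanked by the C9 chain.

Step 14
Reactants: 15 12-TBS ether of the 8α,12-diol
Product: 16 12-(TBS-oxy)-19-(TIPS-oxy)-13,14,15,16,17-pentanorlabdan-8-one (9α-H)
Conditions: Dess–Martin periodinane, CH2Cl2, rt; then DBU (0.2 equiv), toluene, rt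
Reagents that add atoms: none
Why: Dess–Martin oxidation removes the C8 carbinol centre, and base-mediated equilibration through the enolate puts the C9 chain in the equatorial β position (9α-H), the axial alternative suffering from the axial hydrogens on C5 and C7, so any 9-epimer from step 11 converges on 16.

Step 15
Reactants: 16 C8 ketone
Product: 18 C7=C8 enol triflate, via potassium C7 enolate 17 (not isolated)
Conditions: KN(SiMe3)2 (1.1 equiv), THF, −78 °C; then N-(5-chloro-2-pyridyl)triflimide, −78 to −30 °C
Reagents that add atoms: N-(5-chloro-2-pyridyl)triflimide (Comins reagent), Clc1ccc(nc1)N(S(=O)(=O)C(F)(F)F)S(=O)(=O)C(F)(F)F; KN(SiMe3)2, C[Si](C)(C)[N-][Si](C)(C)C.[K+] (potassium kept only in 17)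
Why: Kinetic enolisation followed by O-triflation; the bulky amide takes a proton from the C7 methylene and not the shielded C9 methine next to quaternary C10, which fixes the double bond at C7=C8 and leaves C9 untouched.

Step 16
Reactants: 18 C7=C8 enol triflate
Product: 19 12-(TBS-oxy)-19-(TIPS-oxy)-13,14,15,16-tetranorlabd-7-ene
Conditions: Me2CuLi (from MeLi and CuBr·SMe2, 4 equiv), THF/Et2O, −20 to 0 °C
Reagents that add atoms: lithium dimethylcuprate, [Li+].C[Cu-]C
Why: Organocuprate cross-coupling of an enol triflate replaces OTf by methyl (C17) at the same carbon without moving the double bond, and both silyl ethers are inert.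

Step 17
Reactants: 19 12-(TBS-oxy)-19-(TIPS-oxy)-13,14,15,16-tetranorlabd-7-ene
Product: 20 19-(TIPS-oxy)-13,14,15,16-tetranorlabd-7-en-12-ol
Conditions: CSA (0.1 equiv), MeOH/CH2Cl2 1:1, 0 °C
Reagents that add atoms: none
Why: Acid-catalysed methanolysis of a silyl ether; the unhindered primary TBS ether cleaves orders of magnitude faster than the neopentyl TIPS ether, and the trisubstituted alkene tolerates catalytic sulfonic acid at 0 °C.

Step 18
Reactants: 20 19-(TIPS-oxy)-13,14,15,16-tetranorlabd-7-en-12-ol
Product: 21 12-iodo-19-(TIPS-oxy)-13,14,15,16-tetranorlabd-7-ene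
Conditions: I2, PPh3, imidazole, CH2Cl2, 0 °C to rt
Reagents that add atoms: iodine, II
Why: Appel-type iodination (Garegg–Samuelsson conditions) converts the primary alcohol through its alkoxyphosphonium salt by SN2 at the unhindered C12.

Step 19
Reactants: 21 12-iodo-19-(TIPS-oxy)-13,14,15,16-tetranorlabd-7-ene
Product: 22 19-(TIPS-oxy)-15,16-dinorlabd-7-en-13-yne
Conditions: LiC≡CH·H2NCH2CH2NH2 (3 equiv), DMSO, rt
Reagents that add atoms: lithium acetylide–ethylenediamine complex, [Li+].[C-]#C.NCCN
Why: SN2 alkylation of lithium acetylide in a dipolar aprotic solvent; C12 is primary and two carbons away from the ring, so substitution should outrun elimination.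

Step 20
Reactants: 22 19-(TIPS-oxy)-15,16-dinorlabd-7-en-13-yne
Product: 24 allyl 19-(TIPS-oxy)-16-norlabd-7-en-13-yn-15-oate, via lithium acetylide 23 (not isolated)
Conditions: n-BuLi (1.05 equiv), THF, −78 °C; then ClCO2CH2CH=CH2, −78 to −20 °C
Reagents that add atoms: allyl chloroformate, C=CCOC(=O)Cl; n-butyllithium, [Li]CCCC (lithium kept only in 23)
Why: Acylation of a metalated terminal alkyne with a chloroformate installs C15; the allyl ester is chosen because it can be removed at the end under neutral conditions that leave an angelate alone.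

Step 21
Reactants: 24 allyl 19-(TIPS-oxy)-16-norlabd-7-en-13-yn-15-oate
Product: 25 allyl (13Z)-19-(TIPS-oxy)labda-7,13-dien-15-oate
Conditions: Me2CuLi (from MeLi and CuBr·SMe2, 1.5 equiv), THF, −78 °C; AcOH in THF at −78 °C
Reagents that add atoms: lithium dimethylcuprate, [Li+].C[Cu-]C
Why: Conjugate syn-carbocupration of an ynoate with a Gilman cuprate puts methyl C16 and copper on the same side, so that after protonation with retention C12 and C15 are cis (13Z); THF, −78 °C and a cold quench suppress equilibration through the allenolate, and the ynoate reacts far faster than the allylic ester C–O bond.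

Step 22
Reactants: 25 allyl (13Z)-19-(TIPS-oxy)labda-7,13-dien-15-oate
Product: 26 allyl (13Z)-19-hydroxylabda-7,13-dien-15-oate
Conditions: Bu4NF/AcOH 1:1 (5 equiv), THF, rt to 45 °C
Reagents that add atoms: none
Why: Fluoride desilylation driven by the Si–F bond; buffering with AcOH keeps the medium too weakly basic to hydrolyse the allyl ester or to deprotonate the Z-enoate at its γ positions.

Step 23
Reactants: 26 allyl (13Z)-19-hydroxylabda-7,13-dien-15-oate; 27 angelic acid
Product: 29 allyl (13Z)-19-angeloyloxylabda-7,13-dien-15-oate, via mixed anhydride 28 (not isolated)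
Conditions: 27, 2,4,6-Cl3C6H2COCl, Et3N, toluene, rt; then 26, 80 °C
Reagents that add atoms: 2,4,6-trichlorobenzoyl chloride, O=C(Cl)c1c(Cl)cc(Cl)cc1Cl (atoms kept only in 28)
Why: Yamaguchi-type mixed-anhydride esterification run without DMAP; the alcohol attacks the angeloyl carbonyl because the aroyl carbonyl is blocked by two ortho chlorines, and omitting the nucleophilic catalyst avoids the addition–elimination path that turns angelates into tiglates.

Step 24
Reactants: 29 allyl (13Z)-19-angeloyloxylabda-7,13-dien-15-oate
Product: 30 (13Z)-19-angeloyloxylabda-7,13-dien-15-oic acid (target)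
Conditions: Pd(PPh3)4 (5 mol %), morpholine (5 equiv), THF, rt; dilute citric acid wash
Reagents that add atoms: none
Why: Tsuji–Trost deallylation; zerovalent palladium ionises only the allyl ester, morpholine traps the π-allyl unit, and the neopentyl angelate, both Z olefins and the C7=C8 bond see neither acid nor hydroxide.

## Compound list

1 | (+)-podocarpic acid (12-hydroxypodocarpa-8,11,13-trien-19-oic acid) | OC(=O)[C@@]1(C)CCC[C@]2(C)c3cc(O)ccc3CC[C@@H]12 | starting material
2 | methyl 12-methoxypodocarpa-8,11,13-trien-19-oate | COC(=O)[C@@]1(C)CCC[C@]2(C)c3cc(OC)ccc3CC[C@@H]12 | intermediate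
3 | 12-methoxypodocarpa-8,11,13-trien-19-ol | OC[C@@]1(C)CCC[C@]2(C)c3cc(OC)ccc3CC[C@@H]12 | intermediate
4 | 12-methoxy-19-(triisopropylsilyloxy)podocarpa-8,11,13-triene | CC(C)[Si](C(C)C)(C(C)C)OC[C@@]1(C)CCC[C@]2(C)c3cc(OC)ccc3CC[C@@H]12 | intermediate
5 | ring A 8,9-diacid: C10 bears axial CH3 (C20) and equatorial CO2H (C9), C5 bears equatorial CH2CH2CO2H (C6–C8), C4 bears CH3 (C18) and axial CH2OTIPS (C19) | CC(C)[Si](C(C)C)(C(C)C)OC[C@@]1(C)CCC[C@](C)(C(=O)O)[C@H]1CCC(=O)O | intermediate
6 | as 5, with C8 as methyl ester and C9 as free acid | CC(C)[Si](C(C)C)(C(C)C)OC[C@@]1(C)CCC[C@](C)(C(=O)O)[C@H]1CCC(=O)OC | intermediate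
7 | as 6, with C9 as CH2OH | CC(C)[Si](C(C)C)(C(C)C)OC[C@@]1(C)CCC[C@](C)(CO)[C@H]1CCC(=O)OC | intermediate
8 | as 6, with C9 as CHO | CC(C)[Si](C(C)C)(C(C)C)OC[C@@]1(C)CCC[C@](C)(C=O)[C@H]1CCC(=O)OC | intermediate
9 | as 6, with C10 bearing (E)-CH=CHI (C9=C11) | CC(C)[Si](C(C)C)(C(C)C)OC[C@@]1(C)CCC[C@](C)(/C=C/I)[C@H]1CCC(=O)OC | intermediate
10 | as 6, with C10 bearing (E)-CH=CH–CH2SiMe3 (C9=C11–C12) | CC(C)[Si](C(C)C)(C(C)C)OC[C@@]1(C)CCC[C@](C)(/C=C/C[Si](C)(C)C)[C@H]1CCC(=O)OC | intermediate
11 | cyclisation precursor: as 10, with C8 as CHO | CC(C)[Si](C(C)C)(C(C)C)OC[C@@]1(C)CCC[C@](C)(/C=C/C[Si](C)(C)C)[C@H]1CCC=O | intermediate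
12 | 19-(triisopropylsilyloxy)-13,14,15,16,17-pentanorlabd-11-en-8α-ol (equatorial 8α-OH, equatorial 9β-vinyl, trans-decalin) | CC(C)[Si](C(C)C)(C(C)C)OC[C@@]1(C)CCC[C@]2(C)[C@@H](C=C)[C@H](O)CC[C@@H]12 | intermediate
13 | B-alkyl-9-BBN adduct of 12, boron on C12 (not isolated) | CC(C)[Si](C(C)C)(C(C)C)OC[C@@]1(C)CCC[C@]2(C)[C@@H](CCB3C4CCCC3CCC4)[C@H](O)CC[C@@H]12 | intermediate
14 | 19-(triisopropylsilyloxy)-13,14,15,16,17-pentanorlabdane-8α,12-diol | CC(C)[Si](C(C)C)(C(C)C)OC[C@@]1(C)CCC[C@]2(C)[C@@H](CCO)[C@H](O)CC[C@@H]12 | intermediate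
15 | 12-TBS ether of 14 | CC(C)[Si](C(C)C)(C(C)C)OC[C@@]1(C)CCC[C@]2(C)[C@@H](CCO[Si](C)(C)C(C)(C)C)[C@H](O)CC[C@@H]12 | intermediate
16 | 12-(TBS-oxy)-19-(TIPS-oxy)-13,14,15,16,17-pentanorlabdan-8-one, 9α-H | CC(C)[Si](C(C)C)(C(C)C)OC[C@@]1(C)CCC[C@]2(C)[C@@H](CCO[Si](C)(C)C(C)(C)C)C(=O)CC[C@@H]12 | intermediate
17 | potassium C7=C8 enolate of 16 (not isolated) | CC(C)[Si](C(C)C)(C(C)C)OC[C@@]1(C)CCC[C@]2(C)[C@@H](CCO[Si](C)(C)C(C)(C)C)C([O-])=CC[C@@H]12.[K+] | intermediate
18 | C7=C8 enol triflate of 16 | CC(C)[Si](C(C)C)(C(C)C)OC[C@@]1(C)CCC[C@]2(C)[C@@H](CCO[Si](C)(C)C(C)(C)C)C(OS(=O)(=O)C(F)(F)F)=CC[C@@H]12 | intermediate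
19 | 12-(TBS-oxy)-19-(TIPS-oxy)-13,14,15,16-tetranorlabd-7-ene | CC(C)[Si](C(C)C)(C(C)C)OC[C@@]1(C)CCC[C@]2(C)[C@@H](CCO[Si](C)(C)C(C)(C)C)C(C)=CC[C@@H]12 | intermediate
20 | 19-(TIPS-oxy)-13,14,15,16-tetranorlabd-7-en-12-ol | CC(C)[Si](C(C)C)(C(C)C)OC[C@@]1(C)CCC[C@]2(C)[C@@H](CCO)C(C)=CC[C@@H]12 | intermediate
21 | 12-iodo-19-(TIPS-oxy)-13,14,15,16-tetranorlabd-7-ene | CC(C)[Si](C(C)C)(C(C)C)OC[C@@]1(C)CCC[C@]2(C)[C@@H](CCI)C(C)=CC[C@@H]12 | intermediate
22 | 19-(TIPS-oxy)-15,16-dinorlabd-7-en-13-yne | CC(C)[Si](C(C)C)(C(C)C)OC[C@@]1(C)CCC[C@]2(C)[C@@H](CCC#C)C(C)=CC[C@@H]12 | intermediate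
23 | lithium acetylide of 22 (not isolated) | CC(C)[Si](C(C)C)(C(C)C)OC[C@@]1(C)CCC[C@]2(C)[C@@H](CCC#[C-])C(C)=CC[C@@H]12.[Li+] | intermediate
24 | allyl 19-(TIPS-oxy)-16-norlabd-7-en-13-yn-15-oate | CC(C)[Si](C(C)C)(C(C)C)OC[C@@]1(C)CCC[C@]2(C)[C@@H](CCC#CC(=O)OCC=C)C(C)=CC[C@@H]12 | intermediate
25 | allyl (13Z)-19-(TIPS-oxy)labda-7,13-dien-15-oate | CC(C)[Si](C(C)C)(C(C)C)OC[C@@]1(C)CCC[C@]2(C)[C@@H](CC/C(C)=C\C(=O)OCC=C)C(C)=CC[C@@H]12 | intermediate
26 | allyl (13Z)-19-hydroxylabda-7,13-dien-15-oate | OC[C@@]1(C)CCC[C@]2(C)[C@@H](CC/C(C)=C\C(=O)OCC=C)C(C)=CC[C@@H]12 | intermediate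
27 | angelic acid, (Z)-2-methylbut-2-enoic acid | C/C=C(/C)C(=O)O | starting material
28 | angelic 2,4,6-trichlorobenzoic mixed anhydride (not isolated) | C/C=C(/C)C(=O)OC(=O)c1c(Cl)cc(Cl)cc1Cl | intermediate
29 | allyl (13Z)-19-angeloyloxylabda-7,13-dien-15-oate | C/C=C(/C)C(=O)OC[C@@]1(C)CCC[C@]2(C)[C@@H](CC/C(C)=C\C(=O)OCC=C)C(C)=CC[C@@H]12 | intermediate
30 | (13Z)-19-angeloyloxylabda-7,13-dien-15-oic acid, CNP0249147.1 | C/C=C(/C)C(=O)OC[C@@]1(C)CCC[C@]2(C)[C@@H](CC/C(C)=C\C(=O)O)C(C)=CC[C@@H]12 | target

## Step count and risks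

Total step count: 24. Longest linear sequence: 24 steps (1 to 30); angelic acid 27 enters as bought.

**Step 11.** Protodesilylation of the allylsilane, or Lewis-acid-induced self-condensation of the aldehyde, may outrun attack by C9, which is neopentyl. Facial selectivity at C9 may also be modest.
- The fallback closes the same C8–C9 bond without silicon, by a carbonyl-ene reaction, and sets out from vinyl iodide 9.
- Me2Zn and Pd(PPh3)4 in THF should give the (E)-propenyl methyl ester F1.
- i-Bu2AlH at −78 °C should then give the (E)-propenyl aldehyde F2.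
- Me2AlCl in CH2Cl2 (−78 to 0 °C) is a Lewis acid that also consumes protons. It should drive a type 1 intramolecular ene reaction of the citronellal-to-isopulegol kind.
- In that reaction C9 bonds to C8, a hydrogen of the E-methyl group C12 moves to the equatorial oxygen, and the double bond shifts to C11=C12.
- The route is rejoined at 12.

**Step 4.** Benzylic oxidation at C7 may deactivate the ring. Cleavage may stall at the keto-acid stage. The large excess of oxidant may slowly erode the silyl ether.
- The fallback leaves metal-oxo chemistry for ozone and sets out from 4.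
- Exhaustive ozonolysis (O3, CH2Cl2/MeOH, −78 °C) is followed by alkaline H2O2 (aq NaOH, 0 °C to rt) and acidification.
- The peroxide cuts the ring B 1,2-dione and the α-keto acids that the two Kekulé modes of ozone attack leave, so both modes converge on the same diacid.
- The TIPS ether is stable to base. This detour makes no new isolated compound (F0) and returns at 5.

**Step 23.** Acylation of the neopentyl, axial C19 hydroxyl may be slow, and during long heating the angeloyl unit may isomerise to the E (tigloyl) form.
- The fallback forms the ester bond first and builds the Z olefin afterwards, setting out from 26.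
- DCC and DMAP with 2-[bis(2,2,2-trifluoroethoxy)phosphoryl]propanoic acid in CH2Cl2 should give the C19 phosphonopropionate F3. At this stage there is no olefin geometry to lose.
- A Still–Gennari olefination with acetaldehyde follows (KN(SiMe3)2, 18-crown-6, THF, −78 °C). The phosphonate is by far the most acidic site, and the reaction should give the Z-trisubstituted enoate.
- The route is rejoined at 29.

## Further compounds

F1 | step 11 | (E)-propenyl methyl ester: as 10 with CH3 in place of CH2SiMe3 | CC(C)[Si](C(C)C)(C(C)C)OC[C@@]1(C)CCC[C@](C)(/C=C/C)[C@H]1CCC(=O)OC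
F2 | step 11 | (E)-propenyl aldehyde: as F1 with C8 as CHO | CC(C)[Si](C(C)C)(C(C)C)OC[C@@]1(C)CCC[C@](C)(/C=C/C)[C@H]1CCC=O
F0 | step 4 | none | none
F3 | step 23 | C19 2-[bis(2,2,2-trifluoroethoxy)phosphoryl]propanoate of 26 (both epimers at the phosphonate carbon) | CC(P(=O)(OCC(F)(F)F)OCC(F)(F)F)C(=O)OC[C@@]1(C)CCC[C@]2(C)[C@@H](CC/C(C)=C\C(=O)OCC=C)C(C)=CC[C@@H]12
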